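**Retrosynthetic overview**

The strategy rests on the dihydrofuran ring O1–C2–C3–C3a–C7a fused to the phloroglucinol-type ring: with its C2 aryl group and a carbonyl carbon exocyclic on C3, it is a 5,7-dioxygenated flavanone (2-arylchroman-4-one) that has lost one ring member, the former C4 now sitting outside the ring on C3.
Disconnections, backwards: six O-benzyl groups; the C7 acyl–vinyl bond (chromium-mediated alkenyl addition to a C7 aldehyde, then oxidation); the C7–CHO bond (Vilsmeier–Haack); the C3 aroyl bond (Weinreb amide plus aryllithium); the C3–C3a bond by oxidative 1,2-aryl shift in a (2R)-flavanone; the C2–aryl bond by enantioselective conjugate arylation of a chromone built from phloroacetophenone.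
Ring order: pyranone closed on the phloroglucinol ring, 4-oxyphenyl ring joined at C2, pyranone contracted to the dihydrofuran, then the resorcinol ketone at C3, the formyl carbon at C7, the arylvinyl unit on that carbon, and deprotection last.

Key step: step 5

Assumption: (S)-t-BuPyOx, that is (S)-4-tert-butyl-2-(pyridin-2-yl)-4,5-dihydrooxazole, is taken to give the 2R flavanone by analogy with the facial sense it shows with cyclic enones; this is checked on the first run and the ligand antipode is used if it proves otherwise.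

**Route**

Step 1
Reactants: 1 1-(2,4,6-trihydroxyphenyl)ethan-1-one
Product: 2 1-[2,4-bis(benzyloxy)-6-hydroxyphenyl]ethan-1-one
Conditions: BnBr (2.1 equiv), K2CO3, DMF, 0 °C → rt
Reagents that add atoms: benzyl bromide BrCc1ccccc1
Why: Williamson etherification under a weak base alkylates the two phenols that are not locked in the hydrogen bond to the acetyl carbonyl, so the chelated ortho hydroxyl needed for the pyranone closure stays free.

Step 2
Reactants: 2 1-[2,4-bis(benzyloxy)-6-hydroxyphenyl]ethan-1-one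
Product: 3 (E)-1-[2,4-bis(benzyloxy)-6-hydroxyphenyl]-3-(dimethylamino)prop-2-en-1-one
Conditions: Me2NCH(OMe)2, toluene, 95 °C
Reagents that add atoms: N,N-dimethylformamide dimethyl acetal COC(OC)N(C)C
Why: Condensation of the acetyl methyl group with the amide acetal gives the enaminone and brings in the future chromone C2 as the only new carbon, the chelated phenol taking no part.

Step 3
Reactants: 3 (E)-1-[2,4-bis(benzyloxy)-6-hydroxyphenyl]-3-(dimethylamino)prop-2-en-1-one
Product: 4 5,7-bis(benzyloxy)-4H-chromen-4-one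
Conditions: conc. HCl, CH2Cl2, rt
Reagents that add atoms: none
Why: Acid-promoted addition of the free phenol to the protonated enaminone and loss of dimethylamine (addition–elimination, the standard enaminone chromone synthesis) closes the pyranone under conditions mild enough for the aryl benzyl ethers.

Step 4
Reactants: 4 5,7-bis(benzyloxy)-4H-chromen-4-one; 5 [4-(benzyloxy)phenyl]boronic acid
Product: 6 (2R)-5,7-bis(benzyloxy)-2-[4-(benzyloxy)phenyl]chroman-4-one
Conditions: Pd(OCOCF3)2 (5 mol %), (S)-t-BuPyOx (6 mol %), NH4PF6 (30 mol %), H2O (5 equiv), ClCH2CH2Cl, 60 °C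
Reagents that add atoms: none
Why: This is the enantioselective conjugate addition of an arylboronic acid to a chromone under cationic divalent palladium with a chiral pyridine-oxazoline ligand, in which the arylpalladium species inserts the C2=C3 bond on the face left open by the tert-butyl group and water protonates the palladium enolate before beta-hydride loss, so that C2 is set as R by the ligand (the enantiomeric excess is to be measured by chiral HPLC and raised by recrystallization if needed).

Step 5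
Reactants: 6 (2R)-5,7-bis(benzyloxy)-2-[4-(benzyloxy)phenyl]chroman-4-one
Product: 9 methyl (2R,3R)-4,6-bis(benzyloxy)-2-[4-(benzyloxy)phenyl]-2,3-dihydro-1-benzofuran-3-carboxylate, via methyl enol ether 7 (not isolated), via trans iodanyl dimethyl ketal 8 (not isolated)
Conditions: PhI(OAc)2 (1.2 equiv, added slowly), H2SO4 (cat.), HC(OMe)3, 0 °C → rt; DBU (cat.), CH2Cl2, rt on the crude product only if a cis ester is seen
Reagents that add atoms: trimethyl orthoformate COC(OC)OC
Why: Acid and orthoformate turn the C4 ketone of 6 into methyl enol ether 7, electrophilic trivalent iodine attacks C3 on the face away from the C2 aryl group while methanol adds to C4, and in the resulting trans-diequatorial λ3-iodane 8 the C4–C4a ring bond lies antiperiplanar to the C3–I bond. The electron-rich aryl carbon C4a then shifts from C4 to C3 through a bridged phenonium-type ion as iodobenzene leaves, forming the C3–C3a bond of the product as the C4–C4a bond breaks, and the dimethoxycarbenium ion left at the old C4 gives up a methyl group to acetate to become the exocyclic methyl ester. The closest known reaction is the oxidative ring contraction of flavanones to methyl trans-2-aryl-2,3-dihydrobenzofuran-3-carboxylates with hypervalent iodine or trivalent thallium in trimethyl orthoformate, here applied to a 5,7,4'-tribenzyloxy flavanone. The five-membered dihydrofuran is therefore not closed by a cyclization but arises from the six-membered pyranone by this 1,2-aryl shift. The new C3 centre is set by the stereospecific invertive migration on the trans iodane, which places the ester trans to the C2 aryl group (2R,3R), the arrangement also favoured thermodynamically at this epimerizable position, while C2 is not touched. The step needs C4a to migrate in preference to the C2 aryl group (isoflavone) or to elimination toward C2 (flavone), which the antiperiplanar alignment in 8 and the ortho and para alkoxy donors on ring A should secure, and it needs the enol ether to outcompete ring A for the iodine electrophile, which low temperature and slow addition of the oxidant are meant to ensure.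

Step 6
Reactants: 9 methyl (2R,3R)-4,6-bis(benzyloxy)-2-[4-(benzyloxy)phenyl]-2,3-dihydro-1-benzofuran-3-carboxylate
Product: 10 (2R,3R)-4,6-bis(benzyloxy)-2-[4-(benzyloxy)phenyl]-N-methoxy-N-methyl-2,3-dihydro-1-benzofuran-3-carboxamide
Conditions: MeNH(OMe)·HCl, AlMe3, CH2Cl2, 0 → 40 °C; aq. KNaC4H4O6
Reagents that add atoms: N,O-dimethylhydroxylamine hydrochloride CNOC.Cl
Why: Aminolysis of the hindered methyl ester by the aluminium amide made from trimethylaluminium and the hydroxylamine salt (Weinreb amide formation) is a non-basic acyl substitution, so the C3 hydrogen is not removed and the trans relationship to C2 is kept.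

Step 7
Reactants: 11 4-bromobenzene-1,3-diol
Product: 12 2,4-bis(benzyloxy)-1-bromobenzene
Conditions: BnBr (2.2 equiv), K2CO3, DMF, rt
Reagents that add atoms: benzyl bromide BrCc1ccccc1
Why: Double Williamson etherification of both phenols is straightforward and leaves the aryl bromide for the later halogen–lithium exchange.

Step 8
Reactants: 10 (2R,3R)-4,6-bis(benzyloxy)-2-[4-(benzyloxy)phenyl]-N-methoxy-N-methyl-2,3-dihydro-1-benzofuran-3-carboxamide; 12 2,4-bis(benzyloxy)-1-bromobenzene
Product: 15 [(2R,3R)-4,6-bis(benzyloxy)-2-[4-(benzyloxy)phenyl]-2,3-dihydro-1-benzofuran-3-yl][2,4-bis(benzyloxy)phenyl]methanone, via aryllithium 13 (not isolated), via lithium hemiaminal chelate 14 (not isolated)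
Conditions: 12, n-BuLi, THF, −78 °C; then 10, THF, −78 → −40 °C; aq. NH4Cl
Reagents that add atoms: none
Why: Bromine–lithium exchange gives aryllithium 13, which adds to the Weinreb amide to form the lithium chelate 14 that holds until the aqueous quench, so the ketone forms without over-addition; at −78 °C addition should outpace removal of the C3 hydrogen, and any epimerization at C3 returns to the favoured trans arrangement because C2 is untouched and ring opening from the C3 enolate (the reverse of a 5-endo-trig closure) is stereoelectronically slow.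

Step 9
Reactants: 15 [(2R,3R)-4,6-bis(benzyloxy)-2-[4-(benzyloxy)phenyl]-2,3-dihydro-1-benzofuran-3-yl][2,4-bis(benzyloxy)phenyl]methanone
Product: 17 (2R,3R)-4,6-bis(benzyloxy)-3-[2,4-bis(benzyloxy)benzoyl]-2-[4-(benzyloxy)phenyl]-2,3-dihydro-1-benzofuran-7-carbaldehyde, via C7 iminium chloride 16 (not isolated)
Conditions: POCl3, DMF, 0 → 45 °C; aq. NaOAc, rt
Reagents that add atoms: N,N-dimethylformamide CN(C)C=O; water O
Why: Vilsmeier–Haack formylation is an electrophilic aromatic substitution by the chloroiminium ion that selects the trioxygenated ring A over the ketone-bearing and mono-oxygenated rings, and within ring A it selects C7, which is activated by O1 and the C6 ether (ortho) and the C4 ether (para) and is less crowded than C5 between two benzyloxy groups; hydrolysis of iminium salt 16 gives the aldehyde, whose position is to be confirmed by HMBC and NOE with any C5 isomer removed by chromatography.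

Step 10
Reactants: 18 1-[4-(benzyloxy)phenyl]ethan-1-one
Product: 20 1-[4-(benzyloxy)phenyl]ethenyl trifluoromethanesulfonate, via potassium enolate 19 (not isolated)
Conditions: KN(SiMe3)2, THF, −78 °C; PhNTf2, −78 → 0 °C; Et3N-deactivated silica, used promptly
Reagents that add atoms: N-phenylbis(trifluoromethanesulfonimide) O=S(=O)(N(c1ccccc1)S(=O)(=O)C(F)(F)F)C(F)(F)F
Why: Deprotonation of the methyl ketone with a hindered amide base gives the only possible enolate 19, whose oxygen is sulfonylated by the N-aryl triflimide in a standard enol triflate synthesis that leaves the benzyl ether untouched.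

Step 11
Reactants: 17 (2R,3R)-4,6-bis(benzyloxy)-3-[2,4-bis(benzyloxy)benzoyl]-2-[4-(benzyloxy)phenyl]-2,3-dihydro-1-benzofuran-7-carbaldehyde; 20 1-[4-(benzyloxy)phenyl]ethenyl trifluoromethanesulfonate
Product: 22 1-[(2R,3R)-4,6-bis(benzyloxy)-3-[2,4-bis(benzyloxy)benzoyl]-2-[4-(benzyloxy)phenyl]-2,3-dihydro-1-benzofuran-7-yl]-2-[4-(benzyloxy)phenyl]prop-2-en-1-ol (both carbinol epimers), via alkenylchromium dichloride 21 (not isolated)
Conditions: CrCl2 (4 equiv), NiCl2 (2 mol %), degassed DMF, rt
Reagents that add atoms: none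
Why: In the Nozaki–Hiyama–Kishi reaction zerovalent nickel formed in the flask inserts into the vinyl C–O bond of the triflate and passes the alkenyl group to trivalent chromium, and alkenylchromium 21 adds to the aldehyde but neither to the hindered aryl ketone nor as a base at C3, so only the C7 carbinol forms; its new centre is not controlled and need not be, since it is oxidized in the next step.

Step 12
Reactants: 22 the C7 allylic carbinol (both epimers)
Product: 23 1-[(2R,3R)-4,6-bis(benzyloxy)-3-[2,4-bis(benzyloxy)benzoyl]-2-[4-(benzyloxy)phenyl]-2,3-dihydro-1-benzofuran-7-yl]-2-[4-(benzyloxy)phenyl]prop-2-en-1-one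
Conditions: Dess–Martin periodinane, NaHCO3, CH2Cl2, 0 °C → rt
Reagents that add atoms: none
Why: Dess–Martin oxidation of the allylic and benzylic secondary alcohol under bicarbonate buffering gives the aryl vinyl ketone without acid that could ionize the carbinol and without base that could disturb C3 or add to the new enone, and it removes the uncontrolled carbinol centre.

Step 13
Reactants: 23 the hexa-O-benzyl enone
Product: 24 1-[(2R,3R)-3-(2,4-dihydroxybenzoyl)-4,6-dihydroxy-2-(4-hydroxyphenyl)-2,3-dihydro-1-benzofuran-7-yl]-2-(4-hydroxyphenyl)prop-2-en-1-one (CNP0162111.1)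
Conditions: BCl3, C6HMe5, CH2Cl2, −78 °C; MeOH, −78 °C; no basic wash, reverse-phase purification with an acidic modifier
Reagents that add atoms: none
Why: Boron trichloride cleaves aryl benzyl ethers at −78 °C through the O-coordinated oxonium ion while pentamethylbenzene captures each benzyl cation by Friedel–Crafts alkylation, so neither the electron-rich rings nor the enone are benzylated; no hydrogen is used, so the 1,1-disubstituted alkene survives, and quench and isolation are kept free of base so that the C6 hydroxyl does not add to the enone (6-endo oxa-Michael to an isoflavanone) and C2 and C3 are not disturbed.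

**Compound list**

1 | 1-(2,4,6-trihydroxyphenyl)ethan-1-one | CC(=O)c1c(O)cc(O)cc1O | starting material
2 | 1-[2,4-bis(benzyloxy)-6-hydroxyphenyl]ethan-1-one | CC(=O)c1c(O)cc(OCc2ccccc2)cc1OCc1ccccc1 | intermediate
3 | (E)-1-[2,4-bis(benzyloxy)-6-hydroxyphenyl]-3-(dimethylamino)prop-2-en-1-one | CN(C)/C=C/C(=O)c1c(O)cc(OCc2ccccc2)cc1OCc1ccccc1 | intermediate
4 | 5,7-bis(benzyloxy)-4H-chromen-4-one | O=c1ccoc2cc(OCc3ccccc3)cc(OCc3ccccc3)c12 | intermediate
5 | [4-(benzyloxy)phenyl]boronic acid | OB(O)c1ccc(OCc2ccccc2)cc1 | starting material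
6 | (2R)-5,7-bis(benzyloxy)-2-[4-(benzyloxy)phenyl]chroman-4-one | O=C1c2c(OCc3ccccc3)cc(OCc3ccccc3)cc2O[C@@H](c2ccc(OCc3ccccc3)cc2)C1 | intermediate
7 | (2R)-5,7-bis(benzyloxy)-2-[4-(benzyloxy)phenyl]-4-methoxy-2H-chromene | COC1=C[C@H](c2ccc(OCc3ccccc3)cc2)Oc2cc(OCc3ccccc3)cc(OCc3ccccc3)c12 | intermediate
8 | (2S,3S)-3-[acetoxy(phenyl)-λ3-iodanyl]-5,7-bis(benzyloxy)-2-[4-(benzyloxy)phenyl]-4,4-dimethoxychromane (2,3-trans; C2 geometry as in 6, descriptor changed by the sequence rule only) | COC1(OC)c2c(OCc3ccccc3)cc(OCc3ccccc3)cc2O[C@@H](c2ccc(OCc3ccccc3)cc2)[C@@H]1I(OC(C)=O)c1ccccc1 | intermediate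
9 | methyl (2R,3R)-4,6-bis(benzyloxy)-2-[4-(benzyloxy)phenyl]-2,3-dihydro-1-benzofuran-3-carboxylate (2,3-trans) | c1c(OCc3ccccc3)cc(OCc3ccccc3)c2c1O[C@@H](c1ccc(OCc3ccccc3)cc1)[C@@H]2C(=O)OC | intermediate
10 | (2R,3R)-4,6-bis(benzyloxy)-2-[4-(benzyloxy)phenyl]-N-methoxy-N-methyl-2,3-dihydro-1-benzofuran-3-carboxamide | c1c(OCc3ccccc3)cc(OCc3ccccc3)c2c1O[C@@H](c1ccc(OCc3ccccc3)cc1)[C@@H]2C(=O)N(C)OC | intermediate
11 | 4-bromobenzene-1,3-diol | Oc1ccc(Br)c(O)c1 | starting material
12 | 2,4-bis(benzyloxy)-1-bromobenzene | Brc1ccc(OCc2ccccc2)cc1OCc1ccccc1 | intermediate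
13 | [2,4-bis(benzyloxy)phenyl]lithium | [Li]c1ccc(OCc2ccccc2)cc1OCc1ccccc1 | intermediate
14 | lithium alkoxide of the tetrahedral adduct of 13 to 10 (N-methoxy-N-methyl hemiaminal, either configuration at the new carbon) | c1c(OCc3ccccc3)cc(OCc3ccccc3)c2c1O[C@@H](c1ccc(OCc3ccccc3)cc1)[C@@H]2C(O[Li])(N(C)OC)c1ccc(OCc2ccccc2)cc1OCc1ccccc1 | intermediate
15 | [(2R,3R)-4,6-bis(benzyloxy)-2-[4-(benzyloxy)phenyl]-2,3-dihydro-1-benzofuran-3-yl][2,4-bis(benzyloxy)phenyl]methanone | c1c(OCc3ccccc3)cc(OCc3ccccc3)c2c1O[C@@H](c1ccc(OCc3ccccc3)cc1)[C@@H]2C(=O)c1ccc(OCc3ccccc3)cc1OCc1ccccc1 | intermediate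
16 | N,N-dimethyliminium chloride at C7 of 15 | C[N+](C)=Cc1c(OCc3ccccc3)cc(OCc3ccccc3)c2c1O[C@@H](c1ccc(OCc3ccccc3)cc1)[C@@H]2C(=O)c1ccc(OCc3ccccc3)cc1OCc1ccccc1.[Cl-] | intermediate
17 | (2R,3R)-4,6-bis(benzyloxy)-3-[2,4-bis(benzyloxy)benzoyl]-2-[4-(benzyloxy)phenyl]-2,3-dihydro-1-benzofuran-7-carbaldehyde | O=Cc1c(OCc3ccccc3)cc(OCc3ccccc3)c2c1O[C@@H](c1ccc(OCc3ccccc3)cc1)[C@@H]2C(=O)c1ccc(OCc3ccccc3)cc1OCc1ccccc1 | intermediate
18 | 1-[4-(benzyloxy)phenyl]ethan-1-one | CC(=O)c1ccc(OCc2ccccc2)cc1 | starting material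
19 | potassium 1-[4-(benzyloxy)phenyl]ethen-1-olate | C=C(O[K])c1ccc(OCc2ccccc2)cc1 | intermediate
20 | 1-[4-(benzyloxy)phenyl]ethenyl trifluoromethanesulfonate | C=C(OS(=O)(=O)C(F)(F)F)c1ccc(OCc2ccccc2)cc1 | intermediate
21 | {1-[4-(benzyloxy)phenyl]ethenyl}chromium dichloride | C=C([Cr](Cl)Cl)c1ccc(OCc2ccccc2)cc1 | intermediate
22 | 1-[(2R,3R)-4,6-bis(benzyloxy)-3-[2,4-bis(benzyloxy)benzoyl]-2-[4-(benzyloxy)phenyl]-2,3-dihydro-1-benzofuran-7-yl]-2-[4-(benzyloxy)phenyl]prop-2-en-1-ol (both carbinol epimers) | C=C(C(O)c1c(OCc3ccccc3)cc(OCc3ccccc3)c2c1O[C@@H](c1ccc(OCc3ccccc3)cc1)[C@@H]2C(=O)c1ccc(OCc3ccccc3)cc1OCc1ccccc1)c1ccc(OCc2ccccc2)cc1 | intermediate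
23 | 1-[(2R,3R)-4,6-bis(benzyloxy)-3-[2,4-bis(benzyloxy)benzoyl]-2-[4-(benzyloxy)phenyl]-2,3-dihydro-1-benzofuran-7-yl]-2-[4-(benzyloxy)phenyl]prop-2-en-1-one | C=C(C(=O)c1c(OCc3ccccc3)cc(OCc3ccccc3)c2c1O[C@@H](c1ccc(OCc3ccccc3)cc1)[C@@H]2C(=O)c1ccc(OCc3ccccc3)cc1OCc1ccccc1)c1ccc(OCc2ccccc2)cc1 | intermediate
24 | 1-[(2R,3R)-3-(2,4-dihydroxybenzoyl)-4,6-dihydroxy-2-(4-hydroxyphenyl)-2,3-dihydro-1-benzofuran-7-yl]-2-(4-hydroxyphenyl)prop-2-en-1-one (CNP0162111.1) | C=C(C(=O)c1c(O)cc(O)c2c1O[C@@H](c1ccc(O)cc1)[C@@H]2C(=O)c1ccc(O)cc1O)c1ccc(O)cc1 | target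

**Step count and risks**

Total step count: 13. Longest linear sequence: 11 steps (steps 1–6, 8, 9, 11, 12, 13, from compound 1); steps 7 and 10 make the two side fragments.

The three steps most likely to fail:

Step 5 (ring contraction). The oxidant may attack the very electron-rich ring A instead of C3, ketalization of the donor-deactivated C4 carbonyl may be slow, or the C3 iodane may collapse by elimination to the flavone or by shift of the C2 aryl group instead of C4a. The fallback sets out from 6 and comes back at 9, and runs the same C4a shift as a Wolff rearrangement. The lithium enolate of 6 (LiN(SiMe3)2, THF, −78 °C, formed and trapped cold so that it does not open to the chalcone and racemize C2) is acylated with CF3CO2CH2CF3 to (2R)-5,7-bis(benzyloxy)-2-[4-(benzyloxy)phenyl]-3-(trifluoroacetyl)chroman-4-one F1. Detrifluoroacetylative diazo transfer (MsN3, Et3N, H2O, MeCN, rt) gives the 3-diazoflavanone F2. Irradiation (365 nm, MeOH/THF, rt) expels nitrogen with migration of C4a to C3 to give the ring-contracted ketene F3, which methanol traps as a mixture of 9 and its cis epimer, methyl (2R,3S)-4,6-bis(benzyloxy)-2-[4-(benzyloxy)phenyl]-2,3-dihydro-1-benzofuran-3-carboxylate F4. Catalytic DBU in CH2Cl2 then converges the mixture on the trans ester 9.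

Step 13 (global debenzylation). Chloride or hydrogen chloride may add to the 1,1-disubstituted enone, the freed C6 hydroxyl may close onto the enone under the Lewis acid or during work-up, or cleavage of six ethers may stall. The fallback sets out from 17 and comes back at 24: the benzyl ethers are removed before the enone exists and replaced by silyl ethers that come off under acidic fluoride. Compound 17 is debenzylated (BCl3, C6HMe5, CH2Cl2, −78 °C) to the pentaphenol aldehyde F7, which is persilylated (TBSOTf, 2,6-lutidine, CH2Cl2, 0 °C) to the penta-TBS aldehyde F8. 4'-Hydroxyacetophenone is silylated (TBSCl, imidazole, DMF) to 4'-(tert-butyldimethylsilyloxy)acetophenone F9 and converted as in step 10 (KN(SiMe3)2; PhNTf2) into 1-[4-(tert-butyldimethylsilyloxy)phenyl]ethenyl triflate F10. Nozaki–Hiyama–Kishi coupling of F8 with F10 (CrCl2, NiCl2 cat., DMF) gives the hexa-TBS carbinol F11, Dess–Martin oxidation gives the hexa-TBS enone F12, and HF·pyridine in THF/pyridine at 0 °C releases 24 without chloride, strong Lewis acid or phenoxide.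

Step 8 (aryl ketone formation). The hindered, ortho-substituted aryllithium may act as a base and remove the acidic C3 hydrogen instead of adding to the crowded amide carbonyl, which would return starting material or open the dihydrofuran. The fallback sets out from 10 and comes back at 15. Reduction of the Weinreb amide (i-Bu2AlH, THF, −78 °C) stops at (2R,3R)-4,6-bis(benzyloxy)-2-[4-(benzyloxy)phenyl]-2,3-dihydro-1-benzofuran-3-carbaldehyde F5. Aryllithium 13 adds to this much more reactive and less hindered carbonyl at −78 °C to give the secondary carbinol [4,6-bis(benzyloxy)-2-[4-(benzyloxy)phenyl]-2,3-dihydro-1-benzofuran-3-yl][2,4-bis(benzyloxy)phenyl]methanol F6 as a mixture of carbinol epimers. Dess–Martin oxidation (NaHCO3, CH2Cl2) then gives ketone 15.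

**Further compounds**

F1 | step 5 | (2R)-5,7-bis(benzyloxy)-2-[4-(benzyloxy)phenyl]-3-(trifluoroacetyl)chroman-4-one (C3 unassigned, largely enolized) | O=C1c2c(OCc3ccccc3)cc(OCc3ccccc3)cc2O[C@@H](c2ccc(OCc3ccccc3)cc2)C1C(=O)C(F)(F)F
F2 | step 5 | (2S)-5,7-bis(benzyloxy)-2-[4-(benzyloxy)phenyl]-3-diazochroman-4-one (C2 geometry as in 6; descriptor changed by the sequence rule only) | O=C1c2c(OCc3ccccc3)cc(OCc3ccccc3)cc2O[C@@H](c2ccc(OCc3ccccc3)cc2)C1=[N+]=[N-]
F3 | step 5 | (2S)-4,6-bis(benzyloxy)-2-[4-(benzyloxy)phenyl]-3-(oxomethylidene)-2,3-dihydro-1-benzofuran (ketene; C2 geometry as in 6) | c1c(OCc3ccccc3)cc(OCc3ccccc3)c2c1O[C@@H](c1ccc(OCc3ccccc3)cc1)C2=C=O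
F4 | step 5 | methyl (2R,3S)-4,6-bis(benzyloxy)-2-[4-(benzyloxy)phenyl]-2,3-dihydro-1-benzofuran-3-carboxylate (2,3-cis) | c1c(OCc3ccccc3)cc(OCc3ccccc3)c2c1O[C@@H](c1ccc(OCc3ccccc3)cc1)[C@H]2C(=O)OC
F5 | step 8 | (2R,3R)-4,6-bis(benzyloxy)-2-[4-(benzyloxy)phenyl]-2,3-dihydro-1-benzofuran-3-carbaldehyde | c1c(OCc3ccccc3)cc(OCc3ccccc3)c2c1O[C@@H](c1ccc(OCc3ccccc3)cc1)[C@@H]2C=O
F6 | step 8 | [(2R,3S)-4,6-bis(benzyloxy)-2-[4-(benzyloxy)phenyl]-2,3-dihydro-1-benzofuran-3-yl][2,4-bis(benzyloxy)phenyl]methanol (2,3-trans ring geometry as in 15, C3 descriptor changed by the sequence rule only; both carbinol epimers) | c1c(OCc3ccccc3)cc(OCc3ccccc3)c2c1O[C@@H](c1ccc(OCc3ccccc3)cc1)[C@@H]2C(O)c1ccc(OCc3ccccc3)cc1OCc1ccccc1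
F7 | step 13 | (2R,3R)-3-(2,4-dihydroxybenzoyl)-4,6-dihydroxy-2-(4-hydroxyphenyl)-2,3-dihydro-1-benzofuran-7-carbaldehyde | O=Cc1c(O)cc(O)c2c1O[C@@H](c1ccc(O)cc1)[C@@H]2C(=O)c1ccc(O)cc1O
F8 | step 13 | penta-O-(tert-butyldimethylsilyl) ether of F7 | O=Cc1c(O[Si](C)(C)C(C)(C)C)cc(O[Si](C)(C)C(C)(C)C)c2c1O[C@@H](c1ccc(O[Si](C)(C)C(C)(C)C)cc1)[C@@H]2C(=O)c1ccc(O[Si](C)(C)C(C)(C)C)cc1O[Si](C)(C)C(C)(C)C
F9 | step 13 | 1-[4-(tert-butyldimethylsilyloxy)phenyl]ethan-1-one | CC(=O)c1ccc(O[Si](C)(C)C(C)(C)C)cc1
F10 | step 13 | 1-[4-(tert-butyldimethylsilyloxy)phenyl]ethenyl trifluoromethanesulfonate | C=C(OS(=O)(=O)C(F)(F)F)c1ccc(O[Si](C)(C)C(C)(C)C)cc1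
F11 | step 13 | hexa-O-(tert-butyldimethylsilyl) C7 allylic carbinol (both carbinol epimers) | C=C(C(O)c1c(O[Si](C)(C)C(C)(C)C)cc(O[Si](C)(C)C(C)(C)C)c2c1O[C@@H](c1ccc(O[Si](C)(C)C(C)(C)C)cc1)[C@@H]2C(=O)c1ccc(O[Si](C)(C)C(C)(C)C)cc1O[Si](C)(C)C(C)(C)C)c1ccc(O[Si](C)(C)C(C)(C)C)cc1
F12 | step 13 | hexa-O-(tert-butyldimethylsilyl) ether of 24 | C=C(C(=O)c1c(O[Si](C)(C)C(C)(C)C)cc(O[Si](C)(C)C(C)(C)C)c2c1O[C@@H](c1ccc(O[Si](C)(C)C(C)(C)C)cc1)[C@@H]2C(=O)c1ccc(O[Si](C)(C)C(C)(C)C)cc1O[Si](C)(C)C(C)(C)C)c1ccc(O[Si](C)(C)C(C)(C)C)cc1
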